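## Structural features

The target (23) is a germacrane: one ten-membered carbocycle whose only ring fusion is a 4,5-epoxide, so formally an 11-oxabicyclo[8.1.0]undec-4-ene. In germacrane numbering the ring holds the (E)-trisubstituted olefin C1=C10 (methyl on C10), three plain methylenes (C2, C8, C9) and five contiguous stereocentres: C3 (S, 3-methylbut-2-enoate), C4 (R, fully substituted epoxide carbon with methyl), C5 (R, epoxide CH), C6 (R, acetate) and C7 (S, isopropyl). The epoxide is trans-fused (C3 and C6 on opposite faces of the oxirane); drawn as an extended chain, the C5–O/C6–O pair and the C6–O/C7-isopropyl pair are both anti. Fragile elements are the trisubstituted epoxide between two acyloxy-bearing carbons (acid opening, attack by an ester carbonyl, Payne migration if the C6 oxygen becomes an alkoxide), the two different secondary esters (hydrolysis, and deconjugation of the senecioate) and the medium ring itself. The real difficulty is twofold: five adjacent stereocentres with two differently acylated oxygens, and closure of a strained ten-membered ring with a defined (E)-olefin. The feature exploited is that C8 and C9 are unfunctionalised and that the C9–C10 bond joins an sp3 methylene to the methyl-bearing olefinic carbon on the side of the ring remote from C3–C7. A chain with every stereocentre, both esters and the epoxide in place can therefore be closed there by coupling a C9 alkylborane with a C10 alkenyl iodide.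

## Logic of the disconnections

Atom labels are germacrane labels; compounds are referred to by number.

**C9–C10 of 23.** This sp3–sp2 ring bond lies four atoms from the nearest stereocentre, so cutting it opens the ring to 21 without touching a stereocentre or a heteroatom. C9 becomes the end of a vinyl group (C8=C9), which is hydroborated to 22, and C10 becomes an (E)-alkenyl iodide. The gain is that the medium ring is replaced by a chain that can be built by reagent-controlled acyclic chemistry. The forward step must hydroborate only the monosubstituted olefin, transfer the iodide geometry with retention, and cyclise faster than it oligomerises. The C6 oxygen is taken through this step as the acetate of the target and not as a silyl ether; the structures themselves needed no correction (21 is 7R only because vinyl outranks isopropyl, the spatial arrangement being that of 7S in 23). Carrying the acetate makes the cyclisation product 23 itself, saves two steps and a fluoride treatment next to the epoxide, and never exposes a C6 alkoxide that could undergo Payne migration.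

**C6–O acyl bond of 21.** Removing the acetyl group gives 20. The demand is acylation of a hindered carbinol next to the epoxide under weakly basic, non-nucleophilic conditions.

**C6–C7 of 20.** Cutting here gives 15 and 18. One allylboration then creates C6, C7 and the C8=C9 vinyl group together, and the chain is split into a C1–C6 piece and a six-carbon reagent. The forward step needs an (E)-configured allylboron reagent (for the anti C6/C7 pair) and attack on the Re face of the formyl group of 15, which is also the Felkin–Anh face (5,6-anti).

**C–B and C–C bonds of 18.** The C–B bond is cut with allylic transposition to 17, and the bond between the carbinol carbon and the vinyl group of 17 is cut to 16. The borylation must deliver the linear (E)-isomer.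

**Oxidation level at C6 and the oxirane C–O bonds (15, 14, 13).** 15 comes from 14 by oxidation, and 14 from 13 by tartrate-controlled epoxidation of a primary (E)-allylic alcohol, the most dependable substrate class for that reaction. Epoxidising before C6–C7 is formed avoids a secondary allylic alcohol whose olefin carries a cis methyl group, which is a poor substrate for tartrate control and biased the wrong way under substrate control. The demand is that only C4=C5 reacts and that C3 is already acylated, since a free C3 hydroxyl would be a second allylic alcohol on the same olefin.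

**O–Si bond at C6 and the acyl C–O bond at C3 (13, 12, 10 + 11).** The senecioate must be on before the epoxidation and after the organometallic steps. The demands are esterification without deconjugation and desilylation that leaves esters and iodide alone.

**C10–I/C1–H and C10–CH3 (10, 8, 6).** Syn hydrometallation of a methyl alkyne followed by iodinolysis is the stereospecific source of the (E)-2-iodo-2-alkene; the methyl group is attached by acetylide alkylation. This alkylation is why the C6 oxygen is a silyl ether and not an acetate up to this point. The demand is that the metal ends on the methyl-bearing carbon.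

**C2–C3 of 6.** Cutting gives 3 and 4. An asymmetric propargylation sets C3; the demand is Si-face attack and exclusive SE2′ delivery (homopropargylic, not allenic, alcohol).

**C4=C5 of 3.** Cutting the olefin gives 1 and 2. An (E)-selective Wittig reaction with a stabilised ylide gives the C5 unit with the silyl ether already in place and avoids a selenium-based allylic oxidation.

## Other disconnections considered

Alternative 1: The cut is C6–C7, made transannularly: the carbocycle is traced back to the 13-membered diallylic ether A1, in which an oxygen bridges C6 and C12 and C3 already carries its silyl ether. In the forward step a chiral lithium amide would remove a C6 proton of A1, and the α-oxy allyl anion would add through C6 to C7 in a [2,3]-sigmatropic shift that breaks C12–O and contracts the ring to the trienol A2.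
- In its favour: the ten-membered ring would come from a far less strained macrocycle by a concerted five-centre shift, with no metal and no high dilution for the ring-forming C–C bond. Both ring olefin geometries are carried in from an acyclic triene. Two stereocentres (C6, C7) arise in the key step, whereas the chosen ring closure creates none. On ease of ring formation and on stereocentres made per step this plan is the better one.
- Against it here: A1 has two allylic O–CH2 groups (C6 and C12), and only metalation at C6 leads to A2. The C6/C7 relationship is dictated by the cyclic transition state and cannot be chosen. The absolute sense rests on a chiral base acting on a mobile macrocycle whose only stereocentre (C3) is remote.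
- After the key step A2 would still need saturation of the isopropenyl group beside two ring olefins, a hydroxyl-directed epoxidation of C4=C5 whose facial outcome depends on ring conformation, acetylation, desilylation and senecioylation.
- A2 is a germacra-1(10),4-diene, a class liable to Cope rearrangement and acid-induced transannular cyclisation; the chosen plan avoids this because the epoxide exists before the ring does.
- Comparison: in structure, the chosen plan places all five stereocentres by reagent control on an open chain. In mechanism, its key step has no stereochemical duty but a harder ring closure. In step economy, Alternative 1 would need an estimated nine to ten steps to A1, the contraction and five more, about three more than the route below.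

Alternative 2: The cut is C8–C9, seen as the bond formed in a [3,3] shift: the enone A4 is traced back to the cyclohexanol A3, whose six-membered ring holds C1–C6, with hydroxyl and the 3-methylbut-1-en-2-yl group on C6 and the isopropenyl group on C1, trans to each other. In the forward step the potassium alkoxide of A3 (with a crown ether) would undergo the anionic oxy-Cope rearrangement, forming C8–C9, breaking C1–C6 and giving the enolate of A4.
- In its favour: a strongly driven ring expansion that needs no dilution, with the (E)-C1=C10 geometry secured by a chair transition state. C3, C4 and C5 can be set on a six-membered ring from the chiral pool, where cyclic stereocontrol is strong. The ring-forming event itself should be more dependable than a palladium closure at ten atoms; on that point this plan is the better one. In stereospecific transfer of olefin geometry the two plans are equal.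
- Against it here: A3 needs oxygen on three adjacent ring carbons of a terpene cyclohexane, including the tertiary C4. C7 is set not by the rearrangement but by protonation of a medium-ring enolate. The β-alkoxy ketone A4 could enolise toward C5 and expel the C4 oxygen under the basic conditions. The C6 ketone must then be reduced from the correct face of a flexible ring.
- The C5 oxygen of A4 lies on the face opposite to the epoxide oxygen of 23 while C4 matches. The oxirane would therefore have to be closed by selective activation of the C5 hydroxyl and displacement with inversion by the C4 oxygen, followed by acetylation, desilylation and senecioylation.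
- Comparison: in structure, two of the five stereocentres (C6, C7) would rest on substrate control in a medium ring, against reagent control on a chain in the chosen plan. In mechanism, a pericyclic expansion stands against a cross-coupling. In step economy, an estimated seventeen or more steps stand against thirteen.

Alternative 3: The cut is C5–C10 of a decalin: 23 is traced through the diene A6 to the octalin mesylate A5, which has a tetrasubstituted C4=C5 olefin, the angular methyl on C10 and the leaving group on C1. In the forward step hydroboration would put boron on C4 and hydrogen on C5; methoxide would then form the boronate, whose C4–B electrons build C4=C5 while C5–C10 breaks, C1=C10 forms and the mesylate leaves.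
- In its favour: no macrocyclisation at all, and both ring olefin geometries follow stereospecifically from an antiperiplanar arrangement in a rigid bicycle. C7 comes from the chiral pool, and C3 and C6 can be set under the conformational control of a decalin. The silyl groups of A6 are well matched, since the more labile triethylsilyl ether can be removed first to free the C6 hydroxyl for a directed epoxidation. In certainty of olefin geometry, for two double bonds at once, this plan equals or surpasses the chosen one.
- Against it here: hydroboration of a tetrasubstituted olefin flanked by two silyloxy-bearing carbons is sterically demanding and must be regio- and face-selective. The C4 borane would be β to the C3 silyloxy group, so β-elimination of boron and oxygen, a familiar path for such boranes, would compete and destroy C3.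
- A5 needs oxygen at C1, C3 and C6 of the decalin, a long sequence. A6 is again a 1(10),4-diene with the Cope and transannular liabilities noted above. After the fragmentation, C4=C5 must be epoxidised beside C1=C10 and from the right face, followed by three acylation and deprotection steps.
- Comparison: in structure, the chosen plan never passes through a ring diene. In mechanism, a stereospecific fragmentation with a doubtful hydroboration stands against a non-stereogenic coupling with a doubtful ring size. In step economy, an estimated seventeen or more steps stand against thirteen.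

Key step: step 13

Assumption: the chiral phosphoric acid TRIP is taken to direct boronate additions to the Re face of a formyl group with its (R)-enantiomer and to the Si face with its (S)-enantiomer, as with simple aldehydes.

## Route

Step 1
Reactants: 1 2-[(tert-butyldimethylsilyl)oxy]acetaldehyde; 2 2-(triphenylphosphoranylidene)propanal
Product: 3 (2E)-4-[(tert-butyldimethylsilyl)oxy]-2-methylbut-2-enal
Conditions: 2 (1.1 equiv), toluene, 80 °C
Reagents that add atoms: none
Why: Wittig olefination with a stabilised formyl ylide, which gives the (E)-enal (formyl trans to CH2OSi) under thermodynamic control; the α-branched enal product is less electrophilic than 1, so a second homologation should not compete.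

Step 2
Reactants: 3 (2E)-4-[(tert-butyldimethylsilyl)oxy]-2-methylbut-2-enal; 4 4,4,5,5-tetramethyl-2-(propa-1,2-dien-1-yl)-1,3,2-dioxaborolane (allenylboronic acid pinacol ester)
Product: 6 (4S,5E)-7-[(tert-butyldimethylsilyl)oxy]-5-methylhept-5-en-1-yn-4-ol, via O-pinacolboryl ether 5 (not isolated)
Conditions: (S)-TRIP (5 mol%), 4 Å MS, toluene, −20 °C; aq. NaHCO3
Reagents that add atoms: none
Why: Chiral-phosphoric-acid-catalysed allenylboration (asymmetric propargylation) through a closed six-membered SE2′ transition state, which gives only the homopropargylic alcohol; the (S)-acid should direct C–C formation to the Si face of the formyl group, which sets the carbinol (C3 of the germacrane) as S.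

Step 3
Reactants: 6 (4S,5E)-7-[(tert-butyldimethylsilyl)oxy]-5-methylhept-5-en-1-yn-4-ol
Product: 8 (2E,4S)-1-[(tert-butyldimethylsilyl)oxy]-3-methyloct-2-en-6-yn-4-ol, via dilithium alkoxide acetylide 7 (not isolated)
Conditions: n-BuLi (2.1 equiv), THF, −78 °C; MeI (1.3 equiv), −78 → 0 °C; aq. NH4Cl
Reagents that add atoms: iodomethane, CI
Why: Alkylation of a lithium acetylide; in THF the lithium alkoxide is far less nucleophilic than the acetylide, so methylation should occur on carbon, and the silyl ether (unlike an acetate) is inert to n-BuLi at −78 °C.

Step 4
Reactants: 8 (2E,4S)-1-[(tert-butyldimethylsilyl)oxy]-3-methyloct-2-en-6-yn-4-ol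
Product: 10 (2E,4S,6E)-1-[(tert-butyldimethylsilyl)oxy]-7-iodo-3-methylocta-2,6-dien-4-ol, via alkenylzirconocene chloride 9 (not isolated)
Conditions: Cp2Zr(H)Cl (3.0 equiv), THF, rt → 40 °C; I2, THF, 0 °C
Reagents that add atoms: iodine, II
Why: Hydrozirconation–iodination: the first equivalent of hydride is consumed by the hydroxyl, Zr–H then adds syn to the alkyne and, with excess hydride, equilibrates to the less hindered methyl-bearing carbon; iodinolysis with retention gives the (E)-iodide (C2 trans to iodine), which is the geometry of the ring olefin.

Step 5
Reactants: 10 (2E,4S,6E)-1-[(tert-butyldimethylsilyl)oxy]-7-iodo-3-methylocta-2,6-dien-4-ol; 11 3-methylbut-2-enoic acid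
Product: 12 (2E,4S,6E)-1-[(tert-butyldimethylsilyl)oxy]-7-iodo-3-methylocta-2,6-dien-4-yl 3-methylbut-2-enoate
Conditions: DCC, DMAP (10 mol%), CH2Cl2, 0 °C → rt
Reagents that add atoms: none
Why: Steglich esterification; the C3–O bond is not broken, so the configuration is kept, and using the free acid with only catalytic DMAP avoids the vinylketene route to the deconjugated ester that an acid chloride with amine base would open.

Step 6
Reactants: 12 (2E,4S,6E)-1-[(tert-butyldimethylsilyl)oxy]-7-iodo-3-methylocta-2,6-dien-4-yl 3-methylbut-2-enoate
Product: 13 (2E,4S,6E)-1-hydroxy-7-iodo-3-methylocta-2,6-dien-4-yl 3-methylbut-2-enoate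
Conditions: camphorsulfonic acid (10 mol%), MeOH/CH2Cl2, 0 °C
Reagents that add atoms: none
Why: Acid-catalysed methanolysis of a primary allylic silyl ether, which is fast under conditions that leave the ester and the alkenyl iodide alone; the ester cannot migrate to the new hydroxyl because C3 and C6 are trans across the olefin.

Step 7
Reactants: 13 (2E,4S,6E)-1-hydroxy-7-iodo-3-methylocta-2,6-dien-4-yl 3-methylbut-2-enoate
Product: 14 (1S,3E)-1-[(2R,3R)-3-(hydroxymethyl)-2-methyloxiran-2-yl]-4-iodopent-3-en-1-yl 3-methylbut-2-enoate
Conditions: Ti(OiPr)4, D-(−)-diethyl tartrate, t-BuOOH, 4 Å MS, CH2Cl2, −20 °C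
Reagents that add atoms: tert-butyl hydroperoxide, CC(C)(C)OO
Why: Sharpless asymmetric epoxidation of a primary (E)-allylic alcohol; D-(−)-tartrate delivers oxygen to the face that makes the CH2OH-bearing carbon (C5) R and hence C4 R, the (E) geometry gives the trans epoxide, and only the olefin with the free allylic hydroxyl is epoxidised.

Step 8
Reactants: 14 (1S,3E)-1-[(2R,3R)-3-(hydroxymethyl)-2-methyloxiran-2-yl]-4-iodopent-3-en-1-yl 3-methylbut-2-enoate
Product: 15 (1S,3E)-1-[(2R,3S)-3-formyl-2-methyloxiran-2-yl]-4-iodopent-3-en-1-yl 3-methylbut-2-enoate
Conditions: Dess–Martin periodinane, pyridine, CH2Cl2, 0 °C → rt; used crude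
Reagents that add atoms: none
Why: Buffered hypervalent-iodine oxidation of a primary alcohol; an oxirane carbon α to the formyl group does not epimerise (the descriptor changes from R to S only because CHO outranks C4).

Step 9
Reactants: 16 2-methylpropanal
Product: 17 4-methylpent-1-en-3-ol (racemic)
Conditions: CH2=CHMgBr, THF, 0 °C; aq. NH4Cl
Reagents that add atoms: vinylmagnesium bromide, C=C[Mg]Br
Why: Grignard addition to an aldehyde; the racemic carbinol is sufficient because its stereocentre is erased in the next step.

Step 10
Reactants: 17 4-methylpent-1-en-3-ol
Product: 18 4,4,5,5-tetramethyl-2-[(2E)-4-methylpent-2-en-1-yl]-1,3,2-dioxaborolane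
Conditions: B2pin2, Pd(MeCN)4(BF4)2 (3 mol%), DMSO/MeOH, 40 °C
Reagents that add atoms: bis(pinacolato)diboron, CC1(C)OB(OC1(C)C)B1OC(C)(C)C(C)(C)O1
Why: Palladium-catalysed borylation of an allylic alcohol through an η3-allyl intermediate; boron is delivered to the unsubstituted terminus, which gives the linear (E)-allylboronate, and one boryl unit takes up the hydroxyl.

Step 11
Reactants: 15 (1S,3E)-1-[(2R,3S)-3-formyl-2-methyloxiran-2-yl]-4-iodopent-3-en-1-yl 3-methylbut-2-enoate; 18 4,4,5,5-tetramethyl-2-[(2E)-4-methylpent-2-en-1-yl]-1,3,2-dioxaborolane
Product: 20 (1S,3E)-1-{(2R,3R)-3-[(1R,2R)-1-hydroxy-2-(propan-2-yl)but-3-en-1-yl]-2-methyloxiran-2-yl}-4-iodopent-3-en-1-yl 3-methylbut-2-enoate, via O-pinacolboryl ether 19 (not isolated)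
Conditions: (R)-TRIP (10 mol%), 4 Å MS, toluene, −30 → 0 °C; aq. NaHCO3
Reagents that add atoms: none
Why: Allylboration through a closed chair transition state in which the (E)-γ-isopropyl group is equatorial, so C6 and C7 come out anti; the (R)-acid should direct attack to the Re face of the formyl group (C6 R, C7 R as named with the vinyl group), which is also the Felkin–Anh face anti to the epoxide C–O bond, so catalyst and substrate control are matched.

Step 12
Reactants: 20 (1S,3E)-1-{(2R,3R)-3-[(1R,2R)-1-hydroxy-2-(propan-2-yl)but-3-en-1-yl]-2-methyloxiran-2-yl}-4-iodopent-3-en-1-yl 3-methylbut-2-enoate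
Product: 21 (1S,3E)-1-{(2R,3R)-3-[(1R,2R)-1-(acetyloxy)-2-(propan-2-yl)but-3-en-1-yl]-2-methyloxiran-2-yl}-4-iodopent-3-en-1-yl 3-methylbut-2-enoate
Conditions: Ac2O, pyridine, DMAP (cat.), CH2Cl2, 0 °C → rt
Reagents that add atoms: acetic anhydride, CC(=O)OC(C)=O
Why: DMAP-catalysed acylation, too weakly basic for Payne migration; it installs the final C6 acetate before ring closure, so the cyclisation delivers the target and the hydroxyl cannot consume borane.

Step 13
Reactants: 21 (1S,3E)-1-{(2R,3R)-3-[(1R,2R)-1-(acetyloxy)-2-(propan-2-yl)but-3-en-1-yl]-2-methyloxiran-2-yl}-4-iodopent-3-en-1-yl 3-methylbut-2-enoate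
Product: 23 (1R,2S,4E,8S,9R,10R)-9-(acetyloxy)-1,5-dimethyl-8-(propan-2-yl)-11-oxabicyclo[8.1.0]undec-4-en-2-yl 3-methylbut-2-enoate (the target; germacrane descriptors 3S,4R,5R,6R,7S,1(10)E), via B-alkyl-9-borabicyclononane 22 (not isolated)
Conditions: 9-BBN (1.5 equiv), THF, 0 °C → rt; then syringe pump (10 h) into Pd(dppf)Cl2 (15 mol%), AsPh3 (30 mol%), Cs2CO3 (3 equiv), DMF/THF/H2O, 45 °C, ca. 1 mM
Reagents that add atoms: none
Why: 9-BBN adds to the only monosubstituted olefin (C8=C9) with boron on terminal C9; at room temperature this hindered dialkylborane should leave the trisubstituted iodoalkene, the conjugated enoate, both esters and the epoxide untouched, which is the chemoselectivity the step needs and which the substitution pattern of 21 secures. Aqueous Cs2CO3 converts borane 22 into a hydroxyborate; zerovalent palladium formed from Pd(dppf)Cl2 inserts into the C10–I bond with retention, the primary alkyl group passes from boron to divalent palladium, and reductive elimination from the eleven-membered palladacycle forms C9–C10. The closest known reaction type is the B-alkyl Suzuki–Miyaura macrocyclisation, for which ten-membered rings are at the lower limit. The single ring is closed end to end, the C9 terminus of the chain onto its C10 terminus, by intramolecular cross-coupling. No stereocentre is created: the (E) geometry of C1=C10 is that of the iodide and is retained, and C3–C7 are spectators. The second selectivity needed is ring closure over intermolecular coupling: slow addition of 22 into a dilute catalyst solution keeps its stationary concentration low, the trans-epoxide and the substituted carbons C5–C7 restrict the chain toward folded conformers, the wide bite angle of dppf favours reductive elimination over β-hydride loss, and AsPh3 speeds transmetallation. Both esters are secondary and hindered and should tolerate carbonate at 45 °C, and the acetate keeps the C6 oxygen from becoming an alkoxide that could open the epoxide.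

## Compound list

1 | 2-[(tert-butyldimethylsilyl)oxy]acetaldehyde | O=CCO[Si](C)(C)C(C)(C)C | starting material
2 | 2-(triphenylphosphoranylidene)propanal | CC(C=O)=P(c1ccccc1)(c1ccccc1)c1ccccc1 | starting material
3 | (2E)-4-[(tert-butyldimethylsilyl)oxy]-2-methylbut-2-enal | O=C/C(C)=C/CO[Si](C)(C)C(C)(C)C | intermediate
4 | 4,4,5,5-tetramethyl-2-(propa-1,2-dien-1-yl)-1,3,2-dioxaborolane | C=C=CB1OC(C)(C)C(C)(C)O1 | starting material
5 | O-pinacolboryl ether of 6 (not isolated) | C#CC[C@H](OB1OC(C)(C)C(C)(C)O1)/C(C)=C/CO[Si](C)(C)C(C)(C)C | intermediate
6 | (4S,5E)-7-[(tert-butyldimethylsilyl)oxy]-5-methylhept-5-en-1-yn-4-ol | C#CC[C@H](O)/C(C)=C/CO[Si](C)(C)C(C)(C)C | intermediate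
7 | dilithium alkoxide acetylide of 6 (not isolated) | [Li]C#CC[C@H](O[Li])/C(C)=C/CO[Si](C)(C)C(C)(C)C | intermediate
8 | (2E,4S)-1-[(tert-butyldimethylsilyl)oxy]-3-methyloct-2-en-6-yn-4-ol | CC#CC[C@H](O)/C(C)=C/CO[Si](C)(C)C(C)(C)C | intermediate
9 | (E)-alkenylzirconocene chloride (Zr on C10, O-zirconated at C3; not isolated) | C/C(=C\C[C@H](O[Zr](Cl)(C1C=CC=C1)C1C=CC=C1)/C(C)=C/CO[Si](C)(C)C(C)(C)C)[Zr](Cl)(C1C=CC=C1)C1C=CC=C1 | intermediate
10 | (2E,4S,6E)-1-[(tert-butyldimethylsilyl)oxy]-7-iodo-3-methylocta-2,6-dien-4-ol | C/C(I)=C\C[C@H](O)/C(C)=C/CO[Si](C)(C)C(C)(C)C | intermediate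
11 | 3-methylbut-2-enoic acid | CC(C)=CC(=O)O | starting material
12 | (2E,4S,6E)-1-[(tert-butyldimethylsilyl)oxy]-7-iodo-3-methylocta-2,6-dien-4-yl 3-methylbut-2-enoate | C/C(I)=C\C[C@H](OC(=O)C=C(C)C)/C(C)=C/CO[Si](C)(C)C(C)(C)C | intermediate
13 | (2E,4S,6E)-1-hydroxy-7-iodo-3-methylocta-2,6-dien-4-yl 3-methylbut-2-enoate | C/C(I)=C\C[C@H](OC(=O)C=C(C)C)/C(C)=C/CO | intermediate
14 | (1S,3E)-1-[(2R,3R)-3-(hydroxymethyl)-2-methyloxiran-2-yl]-4-iodopent-3-en-1-yl 3-methylbut-2-enoate | OC[C@H]1O[C@]1(C)[C@@H](OC(=O)C=C(C)C)C/C=C(\C)I | intermediate
15 | (1S,3E)-1-[(2R,3S)-3-formyl-2-methyloxiran-2-yl]-4-iodopent-3-en-1-yl 3-methylbut-2-enoate | O=C[C@H]1O[C@]1(C)[C@@H](OC(=O)C=C(C)C)C/C=C(\C)I | intermediate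
16 | 2-methylpropanal | CC(C)C=O | starting material
17 | 4-methylpent-1-en-3-ol (racemic) | C=CC(O)C(C)C | intermediate
18 | 4,4,5,5-tetramethyl-2-[(2E)-4-methylpent-2-en-1-yl]-1,3,2-dioxaborolane | CC(C)/C=C/CB1OC(C)(C)C(C)(C)O1 | intermediate
19 | O-pinacolboryl ether of 20 (not isolated) | C=C[C@@H](C(C)C)[C@@H](OB1OC(C)(C)C(C)(C)O1)[C@H]1O[C@]1(C)[C@@H](OC(=O)C=C(C)C)C/C=C(\C)I | intermediate
20 | (1S,3E)-1-{(2R,3R)-3-[(1R,2R)-1-hydroxy-2-(propan-2-yl)but-3-en-1-yl]-2-methyloxiran-2-yl}-4-iodopent-3-en-1-yl 3-methylbut-2-enoate | C=C[C@@H](C(C)C)[C@@H](O)[C@H]1O[C@]1(C)[C@@H](OC(=O)C=C(C)C)C/C=C(\C)I | intermediate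
21 | (1S,3E)-1-{(2R,3R)-3-[(1R,2R)-1-(acetyloxy)-2-(propan-2-yl)but-3-en-1-yl]-2-methyloxiran-2-yl}-4-iodopent-3-en-1-yl 3-methylbut-2-enoate (open-chain precursor of the key step) | C=C[C@@H](C(C)C)[C@@H](OC(C)=O)[C@H]1O[C@]1(C)[C@@H](OC(=O)C=C(C)C)C/C=C(\C)I | intermediate
22 | 9-BBN adduct of 21 (boron on C9; not isolated) | C1CC2CCCC(C1)B2CC[C@@H](C(C)C)[C@@H](OC(C)=O)[C@H]1O[C@]1(C)[C@@H](OC(=O)C=C(C)C)C/C=C(\C)I | intermediate
23 | (1R,2S,4E,8S,9R,10R)-9-(acetyloxy)-1,5-dimethyl-8-(propan-2-yl)-11-oxabicyclo[8.1.0]undec-4-en-2-yl 3-methylbut-2-enoate | CC(=O)O[C@H]1[C@H]2O[C@]2(C)[C@@H](OC(=O)C=C(C)C)C/C=C(\C)CC[C@H]1C(C)C | target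

## Step count and least certain steps

Total: 13 steps. Longest linear sequence: 11 steps (1–8, 11–13); steps 9 and 10 form the side branch to 18.

**Step 13 (key step).** The most likely failure is intermolecular coupling and oligomerisation outrunning closure, because the strained eleven-membered palladacycle forms slowly. Prolonged contact with aqueous carbonate could then also saponify the acetate, after which Payne migration would follow, and protodeboronation would compete. The fallback keeps the C9–C10 closure but changes the organometallic and removes the base. It sets out from 22 (made from 21 as in step 13):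
- oxidation with NaBO3·4H2O in THF/H2O would give the primary alcohol F1;
- I2, PPh3 and imidazole at 0 °C would give the primary iodide F2;
- zinc dust with LiCl in THF should insert into the sp3 C–I bond only, giving the alkylzinc iodide F3;
- slow addition of F3 to Pd(dppf)Cl2 in THF/DMF at high dilution would close the ring by an intramolecular Negishi coupling, returning to the route at 23.

**Step 11.** The most likely failure is insufficient facial discrimination: the γ-branched boronate reacts slowly, so uncatalysed background addition with only modest Felkin–Anh control may erode the C5/C6 ratio, and the acid may open the sensitive epoxy aldehyde before C–C bond formation. The fallback is an acid-free, substrate-controlled allylation with divalent chromium. It sets out from 17 and 15: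
- PBr3 in Et2O would convert 17, with allylic transposition, into (2E)-1-bromo-4-methylpent-2-ene F4;
- CrCl2 in THF at 0 °C would turn F4 into the allylchromium reagent F5, which adds to 15 through a chair transition state that gives the anti C6/C7 pair whatever the halide geometry, with Felkin–Anh facial preference;
- the alkenyl iodide is inert to CrCl2 without a nickel co-catalyst;
- the fallback returns at 20.

**Step 4.** The most likely failure is loss of regiocontrol: the zirconium alkoxide formed from the free C3 hydroxyl may steer the metal to C1, or equilibration to the methyl-bearing carbon may be incomplete, giving the regioisomeric iodide. The fallback removes the hydroxyl influence. It sets out from 8: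
- TESCl and imidazole in DMF would give the triethylsilyl ether F6;
- Cp2Zr(H)Cl in THF followed by I2 would give, under purely steric control, the (E)-iodide F7;
- PPTS in MeOH at 0 °C should cleave only the secondary triethylsilyl ether, returning at 10.

**Step 2.** The most likely failure is incomplete enantiocontrol, since an α-branched aliphatic enal fits the chiral pocket less well than the aryl aldehydes for which this catalysis is best established. The fallback separates bond formation from stereocontrol. It sets out from 3:
- propargyl bromide and zinc dust in THF/aq. NH4Cl (Barbier conditions) would give the racemic alcohol F8;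
- immobilised Candida antarctica lipase B with vinyl acetate in hexane should acylate the (R)-enantiomer to the acetate F9 and leave the (S)-alcohol;
- after separation the (S)-alcohol is 6, where the fallback returns, at the cost of at most half the material.

## Further compounds

F1 | step 13 | (1S,3E)-1-{(2R,3R)-3-[(1R,2S)-1-(acetyloxy)-4-hydroxy-2-(propan-2-yl)butyl]-2-methyloxiran-2-yl}-4-iodopent-3-en-1-yl 3-methylbut-2-enoate | OCC[C@@H](C(C)C)[C@@H](OC(C)=O)[C@H]1O[C@]1(C)[C@@H](OC(=O)C=C(C)C)C/C=C(\C)I
F2 | step 13 | (1S,3E)-1-{(2R,3R)-3-[(1R,2S)-1-(acetyloxy)-4-iodo-2-(propan-2-yl)butyl]-2-methyloxiran-2-yl}-4-iodopent-3-en-1-yl 3-methylbut-2-enoate | ICC[C@@H](C(C)C)[C@@H](OC(C)=O)[C@H]1O[C@]1(C)[C@@H](OC(=O)C=C(C)C)C/C=C(\C)I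
F3 | step 13 | alkylzinc iodide derived from F2 (zinc on C9) | I[Zn]CC[C@@H](C(C)C)[C@@H](OC(C)=O)[C@H]1O[C@]1(C)[C@@H](OC(=O)C=C(C)C)C/C=C(\C)I
F4 | step 11 | (2E)-1-bromo-4-methylpent-2-ene | CC(C)/C=C/CBr
F5 | step 11 | [(2E)-4-methylpent-2-en-1-yl]chromium dichloride | CC(C)/C=C/C[Cr](Cl)Cl
F6 | step 4 | (2E,4S)-1-[(tert-butyldimethylsilyl)oxy]-3-methyl-4-[(triethylsilyl)oxy]oct-2-en-6-yne | CC#CC[C@H](O[Si](CC)(CC)CC)/C(C)=C/CO[Si](C)(C)C(C)(C)C
F7 | step 4 | (2E,4S,6E)-1-[(tert-butyldimethylsilyl)oxy]-7-iodo-3-methyl-4-[(triethylsilyl)oxy]octa-2,6-diene | C/C(I)=C\C[C@H](O[Si](CC)(CC)CC)/C(C)=C/CO[Si](C)(C)C(C)(C)C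
F8 | step 2 | (5E)-7-[(tert-butyldimethylsilyl)oxy]-5-methylhept-5-en-1-yn-4-ol (racemic) | C#CCC(O)/C(C)=C/CO[Si](C)(C)C(C)(C)C
F9 | step 2 | (4R,5E)-7-[(tert-butyldimethylsilyl)oxy]-5-methylhept-5-en-1-yn-4-yl acetate | C#CC[C@@H](OC(C)=O)/C(C)=C/CO[Si](C)(C)C(C)(C)C
A1 | alternative 1 | tert-butyl(dimethyl){[(3E,7E,10S,11E)-3,7,11-trimethyl-1-oxacyclotrideca-3,7,11-trien-10-yl]oxy}silane | O1C/C=C(C)/[C@@H](O[Si](C)(C)C(C)(C)C)C/C=C(\C)CC/C=C(C)/C1
A2 | alternative 1 | (3S,6S,7S,1(10)E,4E)-3-[(tert-butyldimethylsilyl)oxy]germacra-1(10),4,11-trien-6-ol | O[C@H]1/C=C(C)/[C@@H](O[Si](C)(C)C(C)(C)C)C/C=C(\C)CC[C@H]1C(C)=C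
A3 | alternative 2 | 7-[(tert-butyldimethylsilyl)oxy]-2,2,7a-trimethyl-4-(3-methylbut-1-en-2-yl)-5-(prop-1-en-2-yl)hexahydro-1,3-benzodioxol-4-ol (alkenyl and isopropenyl groups trans) | O[C@@]1(C(=C)C(C)C)[C@@H]2OC(C)(C)O[C@]2(C)[C@@H](O[Si](C)(C)C(C)(C)C)C[C@H]1C(C)=C
A4 | alternative 2 | (1(10)E)-3-[(tert-butyldimethylsilyl)oxy]-4,5-(isopropylidenedioxy)germacr-1(10)-en-6-one | O=C1[C@@H]2OC(C)(C)O[C@]2(C)[C@@H](O[Si](C)(C)C(C)(C)C)C/C=C(\C)CC[C@H]1C(C)C
A5 | alternative 3 | 3-[(tert-butyldimethylsilyl)oxy]-6-[(triethylsilyl)oxy]eudesm-4-en-1-yl methanesulfonate | CC[Si](CC)(CC)O[C@H]1C2=C(C)[C@@H](O[Si](C)(C)C(C)(C)C)C[C@@H](OS(C)(=O)=O)[C@]2(C)CC[C@H]1C(C)C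
A6 | alternative 3 | (1(10)E,4E)-3-[(tert-butyldimethylsilyl)oxy]-6-[(triethylsilyl)oxy]germacra-1(10),4-diene | CC[Si](CC)(CC)O[C@H]1/C=C(C)/[C@@H](O[Si](C)(C)C(C)(C)C)C/C=C(\C)CC[C@H]1C(C)C
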